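Ring C of the flavanone is cut across O1–C2 and C3–C4, which lie on opposite sides of the pyranone. The C2–C3 unit is then the vinyl group of 2,4,6-trimethoxystyrene, and O1–C8a–C4a–C4 is an ortho-quinone methide of ring A. One chiral-phosphoric-acid-catalysed oxa-Diels–Alder step forms both bonds, closes ring C and sets C2 together with a temporary C4 centre. Its precursor is the dimethyl acetal of a salicylaldehyde that already carries the 7-methoxy group, the 8-prenyl group and a silyl-capped O5. Hydrolysis, oxidation and desilylation finish the target.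

Key step: step 6

Assumption: the route is written for the enantiomer of the phosphoric acid that gives the (2S,4S) series; the sense of induction cannot be predicted with confidence, and one calibration run would settle the choice.

Remark on the structures: adduct 10 with the descriptors (2S,4S) is the 2,4-cis isomer, and C2 keeps the descriptor S in 11, 12 and 13 because the ranking O1 > C1' > C3 > H holds throughout.

Remark on the precursor: O5 carries triisopropylsilyl, not a smaller silyl group. The bulkier group should sharpen the choice between the two phenols in step 3. It should also resist acid-induced loss of silicon from the cationic intermediate of step 6, which would open a second quinone methide through O5 and lead to the 6-prenyl series. It still falls to buffered fluoride at the end.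

Step 1
Reactants: 1 2,4,6-trihydroxybenzaldehyde
Product: 2 2,6-dihydroxy-4-methoxybenzaldehyde
Conditions: Me2SO4 (1.0 equiv), K2CO3 (1.0 equiv), acetone, 0 °C to rt
Reagents that add atoms: dimethyl sulfate COS(=O)(=O)OC
Why: Regioselective Williamson etherification: with one equivalent of base the 4-OH, para to the formyl group and not chelated to it, should be the phenol that is deprotonated and methylated, the two ortho phenols being less acidic through hydrogen bonding to the carbonyl.

Step 2
Reactants: 2 2,6-dihydroxy-4-methoxybenzaldehyde; 3 prenyl bromide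
Product: 4 2,6-dihydroxy-4-methoxy-3-(3-methylbut-2-en-1-yl)benzaldehyde
Conditions: 10% aq. KOH, 3 (0.9 equiv, slow addition), 0 °C to rt; then dilute HCl to pH 5
Reagents that add atoms: none
Why: Nuclear C-alkylation (C-prenylation) of a phloroglucinol-type phenoxide, favoured over O-alkylation in water where the phenoxide oxygens are solvated; C3 and C5 of 2 are equivalent by symmetry, so only one mono-prenyl isomer can form, and a slight deficit of 3 limits double alkylation.

Step 3
Reactants: 4 2,6-dihydroxy-4-methoxy-3-(3-methylbut-2-en-1-yl)benzaldehyde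
Product: 5 2-hydroxy-4-methoxy-3-(3-methylbut-2-en-1-yl)-6-[(triisopropylsilyl)oxy]benzaldehyde
Conditions: iPr3SiCl (1.05 equiv), imidazole (2.2 equiv), DMF, 0 °C
Reagents that add atoms: triisopropylsilyl chloride CC(C)[Si](Cl)(C(C)C)C(C)C
Why: Imidazole-mediated silylation of a phenol: the bulky chlorosilane should select the phenol flanked by H-5 over the one wedged between the formyl and prenyl groups, which leaves free exactly the oxygen that becomes O1 next to the prenyl-bearing C8.

Step 4
Reactants: 5 2-hydroxy-4-methoxy-3-(3-methylbut-2-en-1-yl)-6-[(triisopropylsilyl)oxy]benzaldehyde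
Product: 6 2-(dimethoxymethyl)-5-methoxy-6-(3-methylbut-2-en-1-yl)-3-[(triisopropylsilyl)oxy]phenol
Conditions: HC(OMe)3 (5 equiv), MeOH, PPTS (5 mol%), rt; then Et3N, evaporation, short plug of basic alumina, used at once
Reagents that add atoms: trimethyl orthoformate COC(OC)OC; methanol CO
Why: Acid-catalysed acetalisation of an aldehyde with an orthoformate, which supplies methanol and removes water as methyl formate; the ortho-hydroxy acetal ionises on silica, so it is quenched with base, stripped of volatiles and used without chromatography.

Step 5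
Reactants: 7 2,4,6-trimethoxybenzaldehyde
Product: 8 2,4,6-trimethoxystyrene
Conditions: Ph3PCH3Br (1.3 equiv), KOtBu (1.25 equiv), THF, 0 °C to rt
Reagents that add atoms: methyltriphenylphosphonium bromide C[P+](c1ccccc1)(c1ccccc1)c1ccccc1.[Br-]
Why: Wittig methylenation of an aromatic aldehyde with the non-stabilised ylide Ph3P=CH2, a standard route to styrenes; the electron-rich styrene is stored cold over K2CO3 and used fresh because traces of acid oligomerise it.

Step 6
Reactants: 6 2-(dimethoxymethyl)-5-methoxy-6-(3-methylbut-2-en-1-yl)-3-[(triisopropylsilyl)oxy]phenol; 8 2,4,6-trimethoxystyrene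
Product: 10 (2S,4S)-4,7-dimethoxy-8-(3-methylbut-2-en-1-yl)-2-(2,4,6-trimethoxyphenyl)-5-[(triisopropylsilyl)oxy]chromane (2,4-cis), via methoxy ortho-quinone methide 9 (not isolated)
Conditions: 3,3'-bis(2,4,6-triisopropylphenyl)-1,1'-binaphthyl-2,2'-diyl hydrogen phosphate (10 mol%, used as whichever enantiomer delivers 10), 8 (1.5 equiv), powdered 5 Å MS, toluene, −40 to −20 °C; then Et3N
Reagents that add atoms: none
Why: The phosphoric acid protonates one acetal oxygen of 6 and methanol leaves, giving an oxocarbenium/phosphate ion pair that is the O1-protonated form of the (E)-4-methoxy ortho-quinone methide 9 and is held to the catalyst through O1–H···O=P; the nucleophilic CH2 terminus of 8 then bonds to C4 while O1 closes onto the developing 2,4,6-trimethoxybenzylic cation at C2 in a strongly asynchronous inverse-demand oxa-Diels–Alder reaction. The closest known reaction type is the acid-catalysed (4+2) cycloaddition of ortho-quinone methides released from salicylaldehyde acetals with styrenes to give 2,4-cis-4-alkoxyflavans, combined with chiral BINOL-phosphate catalysis of ortho-quinone methide cycloadditions. Ring C is closed as a six-membered ring in a (4+2) mode across the heterodiene O1=C8a–C4a=C4, with O1–C2 and C3–C4 as the two new bonds. C4 is set by the phosphate, whose 3,3'-aryl groups shield one face of the planar C4 terminus of the ion pair, and C2 is set relative to C4 by the endo approach of the trimethoxyphenyl group to the (E)-configured heterodiene, which gives the 2,4-cis adduct; any trans isomer is removed by chromatography here, before C4 is erased, because its C2 configuration need not match. The step needs regioselectivity, secured by the three methoxy groups of 8 that place positive charge at C2 and nucleophilicity at CH2, and site selectivity between O1 and O5, secured by the triisopropylsilyl cap that lets only O1 become the quinone methide oxygen so that the prenyl group ends at C8. It also needs the prenylphenol of 6 to survive, which a weak acid at low temperature and sieves that take up methanol should secure.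

Step 7
Reactants: 10 (2S,4S)-4,7-dimethoxy-8-(3-methylbut-2-en-1-yl)-2-(2,4,6-trimethoxyphenyl)-5-[(triisopropylsilyl)oxy]chromane
Product: 11 (2S)-7-methoxy-8-(3-methylbut-2-en-1-yl)-2-(2,4,6-trimethoxyphenyl)-5-[(triisopropylsilyl)oxy]chroman-4-ol, mixture of C4 epimers
Conditions: PPTS (0.2 equiv), THF/H2O (4:1), 0 °C to rt
Reagents that add atoms: water O
Why: SN1 solvolysis of a benzylic ether: C4 ionises under very weak acid because the cation is stabilised by O1, O5 and O7 and peri strain to the silyloxy group is relieved, whereas the poorly basic aryl ether O1 does not leave from C2, so C2 should stay S while C4 is scrambled without consequence.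

Step 8
Reactants: 11 (2S)-7-methoxy-8-(3-methylbut-2-en-1-yl)-2-(2,4,6-trimethoxyphenyl)-5-[(triisopropylsilyl)oxy]chroman-4-ol
Product: 12 (2S)-7-methoxy-8-(3-methylbut-2-en-1-yl)-2-(2,4,6-trimethoxyphenyl)-5-[(triisopropylsilyl)oxy]chroman-4-one
Conditions: Dess–Martin periodinane (1.3 equiv), NaHCO3 (5 equiv), CH2Cl2, 0 °C to rt
Reagents that add atoms: none
Why: Dess–Martin oxidation of a secondary benzylic alcohol under hydrogen carbonate buffer should convert both C4 epimers into the same ketone without acid that could ionise C4 or base that could open ring C.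

Step 9
Reactants: 12 (2S)-7-methoxy-8-(3-methylbut-2-en-1-yl)-2-(2,4,6-trimethoxyphenyl)-5-[(triisopropylsilyl)oxy]chroman-4-one
Product: 13 (2S)-5-hydroxy-7-methoxy-8-(3-methylbut-2-en-1-yl)-2-(2,4,6-trimethoxyphenyl)chroman-4-one (CNP0307910.1)
Conditions: Bu4NF (1.1 equiv), AcOH (1.5 equiv), THF, 0 °C; pH 7 buffer work-up
Reagents that add atoms: none
Why: Fluoride-mediated cleavage of an aryl silyl ether, fast here because the departing phenoxide is conjugated with the C4 carbonyl; acetic acid keeps the medium non-basic, so retro-oxa-Michael opening to the chalcone and loss of the C2 configuration should not occur.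

Compound list
1 | 2,4,6-trihydroxybenzaldehyde | O=Cc1c(O)cc(O)cc1O | starting material
2 | 2,6-dihydroxy-4-methoxybenzaldehyde | COc1cc(O)c(C=O)c(O)c1 | intermediate
3 | prenyl bromide (1-bromo-3-methylbut-2-ene) | CC(C)=CCBr | starting material
4 | 2,6-dihydroxy-4-methoxy-3-(3-methylbut-2-en-1-yl)benzaldehyde | COc1cc(O)c(C=O)c(O)c1CC=C(C)C | intermediate
5 | 2-hydroxy-4-methoxy-3-(3-methylbut-2-en-1-yl)-6-[(triisopropylsilyl)oxy]benzaldehyde | COc1cc(O[Si](C(C)C)(C(C)C)C(C)C)c(C=O)c(O)c1CC=C(C)C | intermediate
6 | 2-(dimethoxymethyl)-5-methoxy-6-(3-methylbut-2-en-1-yl)-3-[(triisopropylsilyl)oxy]phenol | COC(OC)c1c(O)c(CC=C(C)C)c(OC)cc1O[Si](C(C)C)(C(C)C)C(C)C | intermediate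
7 | 2,4,6-trimethoxybenzaldehyde | COc1cc(OC)c(C=O)c(OC)c1 | starting material
8 | 2,4,6-trimethoxystyrene | C=Cc1c(OC)cc(OC)cc1OC | intermediate
9 | (6E)-3-methoxy-6-(methoxymethylidene)-2-(3-methylbut-2-en-1-yl)-5-[(triisopropylsilyl)oxy]cyclohexa-2,4-dien-1-one (not isolated) | CO/C=C1/C(=O)C(CC=C(C)C)=C(OC)C=C1O[Si](C(C)C)(C(C)C)C(C)C | intermediate
10 | (2S,4S)-4,7-dimethoxy-8-(3-methylbut-2-en-1-yl)-2-(2,4,6-trimethoxyphenyl)-5-[(triisopropylsilyl)oxy]chromane, 2,4-cis | COc1cc(OC)c([C@@H]2C[C@H](OC)c3c(O[Si](C(C)C)(C(C)C)C(C)C)cc(OC)c(CC=C(C)C)c3O2)c(OC)c1 | intermediate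
11 | (2S)-7-methoxy-8-(3-methylbut-2-en-1-yl)-2-(2,4,6-trimethoxyphenyl)-5-[(triisopropylsilyl)oxy]chroman-4-ol, both C4 epimers, C4 left undefined | COc1cc(OC)c([C@@H]2CC(O)c3c(O[Si](C(C)C)(C(C)C)C(C)C)cc(OC)c(CC=C(C)C)c3O2)c(OC)c1 | intermediate
12 | (2S)-7-methoxy-8-(3-methylbut-2-en-1-yl)-2-(2,4,6-trimethoxyphenyl)-5-[(triisopropylsilyl)oxy]chroman-4-one | COc1cc(OC)c([C@@H]2CC(=O)c3c(O[Si](C(C)C)(C(C)C)C(C)C)cc(OC)c(CC=C(C)C)c3O2)c(OC)c1 | intermediate
13 | (2S)-5-hydroxy-7-methoxy-8-(3-methylbut-2-en-1-yl)-2-(2,4,6-trimethoxyphenyl)chroman-4-one | COc1cc(OC)c([C@@H]2CC(=O)c3c(O)cc(OC)c(CC=C(C)C)c3O2)c(OC)c1 | target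

Total step count: 9.
Longest linear sequence: 8 steps (1 → 2 → 4 → 5 → 6 → 10 → 11 → 12 → 13; steps 1–4 and 6–9).

Steps most likely to fail

Step 6. The risks are weak facial discrimination within the phosphate/oxocarbenium ion pair, incomplete endo preference, and acid-induced oligomerisation of the styrene that starves the cycloaddition. The fallback sets out from 6 and 8 and gives up catalyst control. The same cycloaddition is run with an achiral acid (diphenyl hydrogen phosphate, 10 mol%, 5 Å MS, CH2Cl2, −20 °C), which is the established racemic mode of this reaction, and should give the racemic 2,4-cis adduct F1. Preparative chromatography on a chiral stationary phase (amylose tris(3,5-dimethylphenylcarbamate), supercritical CO2/MeOH) would then separate 10 from its (2R,4R) enantiomer F2. The configuration would be assigned by circular dichroism after a sample is converted into 13. The route is rejoined at 10.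

Step 7. The risks are loss of a C3 proton from the C4 cation, which diverts material into the flav-3-ene, and reversible ionisation of the O1–C2 bond, which would erode the configuration at C2. The fallback sets out from 10 and replaces hydrolysis by oxidation. DDQ (1.2 equiv) in CH2Cl2/pH 7 phosphate buffer at 0 °C is the known oxidative cleavage of electron-rich benzylic methyl ethers: hydride is abstracted from C4, the oxocarbenium ion is hydrated and methanol is lost. It should give the ketone directly, without acid and without alcohol 11. The route is rejoined at 12 and no new compound is made (none F0).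

Step 2. The risks are O-alkylation and a second C-alkylation competing with mono-C-prenylation. The fallback sets out from 2 and builds the prenyl group by rearrangement. One of the two equivalent phenols is O-alkylated with 3-chloro-3-methylbut-1-yne (K2CO3, KI, CuI cat., acetone, 50 °C) to give 2-hydroxy-4-methoxy-6-[(2-methylbut-3-yn-2-yl)oxy]benzaldehyde F3. Semi-hydrogenation (H2, Pd on CaCO3 poisoned with Pb(OAc)2, quinoline, EtOAc) gives 2-hydroxy-4-methoxy-6-[(2-methylbut-3-en-2-yl)oxy]benzaldehyde F4. An aromatic Claisen rearrangement (N,N-diethylaniline, 120 °C) then delivers the allyl unit with allylic transposition to the only free ortho carbon. The route is rejoined at 4.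

Further compounds
F1 | step 6 | racemic 2,4-cis-4,7-dimethoxy-8-(3-methylbut-2-en-1-yl)-2-(2,4,6-trimethoxyphenyl)-5-[(triisopropylsilyl)oxy]chromane (equal parts of the two enantiomers) | COc1cc(OC)c([C@@H]2C[C@H](OC)c3c(O[Si](C(C)C)(C(C)C)C(C)C)cc(OC)c(CC=C(C)C)c3O2)c(OC)c1.COc1cc(OC)c([C@H]2C[C@@H](OC)c3c(O[Si](C(C)C)(C(C)C)C(C)C)cc(OC)c(CC=C(C)C)c3O2)c(OC)c1
F2 | step 6 | (2R,4R)-4,7-dimethoxy-8-(3-methylbut-2-en-1-yl)-2-(2,4,6-trimethoxyphenyl)-5-[(triisopropylsilyl)oxy]chromane | COc1cc(OC)c([C@H]2C[C@@H](OC)c3c(O[Si](C(C)C)(C(C)C)C(C)C)cc(OC)c(CC=C(C)C)c3O2)c(OC)c1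
F0 | step 7 | none | none
F3 | step 2 | 2-hydroxy-4-methoxy-6-[(2-methylbut-3-yn-2-yl)oxy]benzaldehyde | COc1cc(O)c(C=O)c(OC(C)(C)C#C)c1
F4 | step 2 | 2-hydroxy-4-methoxy-6-[(2-methylbut-3-en-2-yl)oxy]benzaldehyde | COc1cc(O)c(C=O)c(OC(C)(C)C=C)c1
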